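## The problem

Target 30 (CNP0273287.1) is a guaiane: a cyclopentenone (C1–C5, C3 ketone, tetrasubstituted C4=C5 alkene with the C4 methyl) fused along C1–C5 to a seven-membered ring (C1, C5–C10; C11 is the carbinol carbon on C7, C14 the methyl carbon on C10, C15 the methyl carbon on C4). The seven-membered ring carries five stereocentres: the ring-fusion carbinol C1, C6 (free allylic alcohol), C7 (bearing the acetoxylated C11), C8 (angelate) and C10 (methyl). The oxygens at C6 and C8, C11 on C7 and the C10 methyl all lie on one face (β); only the C1 hydroxyl lies on the other (α), so C6/C7/C8 form a crowded all-cis triad. C6 can control C7 (protonation of a C7=C8 enol derivative anti to the C6 oxygen) and, through C7, C8 (hydride anti to C11). C1 and C10 lie across the ring and must be set by the facial bias of the three β substituents and by the C1 hydroxyl acting as a directing group for C10. Four oxygens must end in four different states: secondary angelate, tertiary acetate, free secondary and free tertiary hydroxyl. The angelate (Z to E isomerisation; no tolerance for hydride, enolate or hydrogenation conditions), the C1 carbinol (a tertiary allylic β-hydroxy ketone, prone to dehydration and retro-aldol cleavage) and the C11 oxygen (β to C8 and eliminated whenever C8 is a ketone) will not survive rough treatment. The enabling feature is the C9 methylene between C8 and C10 together with the C5–C6 bond beside the ring fusion: with C8 at ketone level and C1=C10 as an alkene, the seven-membered ring is a cyclohepta-1,4-diene (C1=C10, C7=C8), the product of a divinylcyclopropane rearrangement between a C10 carbenoid carrying the C1=C5 vinyl group and a C9=C8–C7=C6 diene.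

## Retrosynthesis

**Acyl groups and the C6 ether (30 back to 25).** The three C–O bonds to the acyl and benzyl groups are cut last. Target 30 comes from PMB ether 29, which comes from angelate 28 by acetylation of the C11 hydroxyl, and 28 comes from triol 25 and angelic acid 26. The secondary C8 hydroxyl is acylated before the tertiary C11 hydroxyl because the reverse order has no selectivity. The C6 ether stays until the end so that C6–OH never competes. The forward reactions must install the angelate without Z/E isomerisation and acetylate the C11 hydroxyl in preference to the ring-fusion C1 hydroxyl.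

**C4 methyl and C4=C5 alkene (25 back to 22).** The C4–C15 bond and the C4=C5 unsaturation are removed: 25 comes from the bis-silyl ether 24, 24 from methyl ketone 23 by dehydrogenation, and 23 from ketone 22 by methylation. This is done only after C1 has become a carbinol. While C1=C10 is an enoate, C2 is the most acidic position. Once C1 is quaternary and carries an alkoxide, enolisation goes to C4 and dehydrogenation can only run to C4–C5. The precursor 22 is a plain cyclopentanone; the forward reactions must be α′-selective and must not open the β-hydroxy ketone.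

**C1 hydroxyl and C10 methyl (22 back to 17).** Ketone 22 comes from ketal 21, and 21 from the exocyclic alkene 20 by hydrogenation (C10–H bond). Alkene 20 comes from epoxy alcohol 18 through iodide 19 (C1–O retained, C14–O removed), and 18 from allylic alcohol 17 (C1–O and C10–O bonds). Direct hydration of a tetrasubstituted C1=C10 alkene would have no regiocontrol. Epoxidation and reductive opening of the enoate itself would leave C10 to an uncontrolled protonation. The allylic transposition puts oxygen only on C1 and lets that hydroxyl deliver hydrogen to C10. The epoxidation must occur on the α face, which carries only hydrogens.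

**C7 and C8 (17 back to 13).** No skeletal bond is cut. Alcohol 17 comes from ester 16, 16 from alcohol 15, 15 from ketone 14, and 14 from the silyl enol ether 13. The C7=C8 enol ether of 13 is the latent C8 carbinol; unmasking it creates C7 by protonation and C8 by hydride addition, both under control of the C6 ether. The ketone 14 must be made and consumed without epimerisation at C7 or β-elimination.

**Seven-membered ring (13 back to 6 and 11).** C9–C10 and C5–C6 are cut, through the cis-divinylcyclopropane 12, to vinyldiazoacetate 6 and 2-silyloxydiene 11. Against cuts that go through medium rings or 1,4-diketones, this one joins two small achiral fragments intermolecularly, forms the ring by a sigmatropic shift, and places ester, ketal, enol ether and ether at C10, C3, C8 and C6 at four distinguishable oxidation levels. The forward reaction must cyclopropanate only C9=C8, give the cis-divinyl isomer, and set C6 absolutely from the catalyst; C5 is set relative to C6 and later becomes sp2.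

**Carbenoid precursor (6 back to 1 and 3).** Diazo ester 6 comes from β,γ-unsaturated ester 5 by diazo transfer. Ester 5 is cut at C1–C10 into enol triflate 2 and the zinc enolate 4 of methyl bromoacetate 3, and 2 comes from ketal ketone 1. The ketal fixes the enolisation of 1 away from C2 and hence the C1=C5 position of the vinyl group.

**Diene (11 back to 7 and 8).** Diene 11 comes from hydroxy enone 10 by double silylation. Enone 10 is cut at one C11–CH3 bond to the symmetrical diketone 9, and 9 comes from the ethoxymethylidene diketone 7 and 4-methoxybenzyl alcohol 8 by alkoxy exchange. Formylating a methyl ketone at its hindered methylene carbon would go to the methyl group instead. The symmetry of 9 removes that regiochemical question and leaves only mono-addition and enol ether geometry to control.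

## Roads not taken

**Alternative 1:** The C1–C5 bond is cut, giving a ten-membered carbocyclic ketone. In the forward direction an alkylaluminium chloride activates the C1 ketone, C5 of the C4=C5 alkene attacks it in a transannular carbonyl-ene reaction, the allylic C3 hydrogen is transferred, and both rings close to give the hydroazulenol silyl enol ether A1.
- Merits: both rings, the C1 carbinol and the enone precursor arise in one step with C6, C7, C8, C10 and the C11 acetate already in place. A1 is one oxidation away from the C4-methyl enone, so the end game is clearly shorter than the chosen one, which spends about eight operations on C1, C10 and the cyclopentenone.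
- Weak points: the difficulty moves into the ten-membered ring, which must be made with four stereocentres, an epimerisable C10 next to the ketone, a tertiary acetate and three silyl ethers. The face of attack at C1 and C5 depends on medium-ring conformation and is hard to predict. The Lewis acid can ionise the allylic silyl ether or divert the ene reaction to the C15 hydrogens.
- Comparison: better in step economy after the key step. The chosen plan offers a ring-forming step that is intermolecular, catalytic and precedented, no medium ring, and absolute stereocontrol from a catalyst.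

**Alternative 2:** The C6–C7 bond is cut (and the O–C12 bond re-formed), giving a ten-membered cyclic α-stannyl bis-allylic ether. Tin–lithium exchange at C6 triggers a [2,3]-Wittig shift that forms C6–C7, cleaves O–C12 and contracts the ether to the carbocycle A2, with a free C6 hydroxyl and a C7 isopropenyl group.
- Merits: the five-membered ring arrives complete (C4 methyl, C4=C5, protected C1 oxygen, C3 ketal) together with the C10 methyl and C8 oxygen, so none of the late cyclopentenone work of the chosen plan is needed. C6 and C7 are created together in a concerted suprafacial step.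
- Weak points: the substrate is a medium-ring ether with a configurationally defined α-stannyl carbon and a tetrasubstituted alkene. Whether the medium-ring transition state gives the all-cis C6/C7/C8 relationship is not predictable, and the [1,2]-shift competes. C11 still has to be oxygenated (hydration of the isopropenyl group) and acetylated while the liberated C6 hydroxyl is protected again.
- Comparison: superior for ring A and C1. The chosen plan avoids the medium ring and stoichiometric tin, has the C11 oxygen in place from the start, and takes C6 from a catalyst.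

**Alternative 3:** C5–C6 and C7–C8 are cut in a De Mayo sequence. A silicon-tethered enol ether of a 2-substituted cyclopentane-1,3-dione adds photochemically to a C6=C7 enol ether, fluoride releases the cyclobutanol, and retro-aldol cleavage of C5–C8 expands the ring by two carbons to the cycloheptane-1,4-dione A3.
- Merits: cheap starting material; the cis C6/C7 relationship comes from the tethered cycloaddition; C1 and C8 are at the correct oxidation level and both methyl groups are present. The C1 carbinol would arise from an intramolecular aldol reaction, the natural retron of the β-hydroxy ketone, which is more direct than the epoxidation and transposition used here.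
- Weak points: A3 has three ketones (C1, C3, C8), of which only C8 may be reduced, and three epimerisable centres (C4, C5, C10). The aldol must give the α hydroxyl at C1 without dehydrating. C7 sits next to a ketone with two β leaving groups. The benzyl ether must be removed in the presence of the angelate and the enone. Absolute configuration has to come from the dione or a chiral tether.
- Comparison: better for C1 and the methyl groups. The chosen plan keeps C3, C8 and C10 at three different oxidation levels from the outset, needs no photochemistry, and sets C6 catalytically.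

Key step: step 7

Assumption: 1,4-dioxaspiro[4.4]nonan-7-one 1 and 3-(ethoxymethylidene)pentane-2,4-dione 7 are treated as purchasable. α is the face of the bicycle carrying the C1 hydroxyl of the target, β the opposite face. PMB = 4-methoxybenzyl, TES = triethylsilyl, TBS = tert-butyldimethylsilyl. Guaiane numbering is used for the bicyclic compounds.

## Route

Step 1
Reactants: 1 1,4-dioxaspiro[4.4]nonan-7-one
Product: 2 1,4-dioxaspiro[4.4]non-7-en-7-yl trifluoromethanesulfonate
Conditions: LiN(SiMe3)2, THF, −78 °C; PhNTf2, −78 → 0 °C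
Reagents that add atoms: N-phenylbis(trifluoromethanesulfonimide), O=S(=O)(N(c1ccccc1)S(=O)(=O)C(F)(F)F)C(F)(F)F
Why: Kinetic deprotonation occurs at the CH2 remote from the ketal (the CH2 between carbonyl and ketal is hindered and its enolate would have a β-alkoxy leaving group), and O-triflation of the enolate gives the enol triflate with the alkene in the future C1=C5 position.

Step 2
Reactants: 2 1,4-dioxaspiro[4.4]non-7-en-7-yl trifluoromethanesulfonate; 3 methyl bromoacetate
Product: 5 methyl 2-(1,4-dioxaspiro[4.4]non-7-en-7-yl)acetate, via bromozinc ester enolate 4 (not isolated)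
Conditions: Zn dust (Me3SiCl-activated), THF, 25 °C; then 2, Pd2(dba)3 (zerovalent palladium, 2.5 mol %), XPhos, THF, 50 °C
Reagents that add atoms: none
Why: Negishi-type cross-coupling of a Reformatsky zinc enolate with an alkenyl triflate forms the C1–C10 bond under neutral conditions, so the alkene stays β,γ to the ester.

Step 3
Reactants: 5 methyl 2-(1,4-dioxaspiro[4.4]non-7-en-7-yl)acetate
Product: 6 methyl 2-diazo-2-(1,4-dioxaspiro[4.4]non-7-en-7-yl)acetate
Conditions: 4-acetamidobenzenesulfonyl azide, DBU, MeCN, 0 °C; used promptly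
Reagents that add atoms: 4-acetamidobenzenesulfonyl azide, CC(=O)Nc1ccc(cc1)S(=O)(=O)N=[N+]=[N-]
Why: Diazo transfer to the doubly activated (allylic and α to the ester) methylene through its DBU-generated dienolate is the standard entry to vinyldiazoacetates; the ketal keeps C2 non-acidic.

Step 4
Reactants: 7 3-(ethoxymethylidene)pentane-2,4-dione; 8 4-methoxybenzyl alcohol
Product: 9 3-[(4-methoxybenzyloxy)methylidene]pentane-2,4-dione
Conditions: PPTS (2 mol %), toluene, 80 °C, reduced pressure (EtOH removed)
Reagents that add atoms: none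
Why: Alkoxy exchange by addition–elimination at the methine carbon of an alkoxymethylidene 1,3-diketone, driven by removal of ethanol; the two acetyl groups are equivalent, so no regio- or geometric isomers can arise.

Step 5
Reactants: 9 3-[(4-methoxybenzyloxy)methylidene]pentane-2,4-dione
Product: 10 (E)-4-hydroxy-3-[(4-methoxybenzyloxy)methylidene]-4-methylpentan-2-one
Conditions: MeLi (1.1 equiv), CeCl3 (1.2 equiv), THF, −78 °C
Reagents that add atoms: methyllithium, [Li]C
Why: Organocerium 1,2-addition to a conjugated ketone suppresses conjugate addition–elimination and enolisation, and the resulting alkoxide deactivates the remaining vinylogous-ester carbonyl against a second addition; the (E) isomer (ether oxygen anti to the remaining acetyl) is the preferred push–pull geometry and the isomers can equilibrate through the dipolar resonance form.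

Step 6
Reactants: 10 (E)-4-hydroxy-3-[(4-methoxybenzyloxy)methylidene]-4-methylpentan-2-one
Product: 11 (1E)-1-(4-methoxybenzyloxy)-3-(triethylsilyloxy)-2-[2-(triethylsilyloxy)propan-2-yl]buta-1,3-diene
Conditions: TESOTf (2.5 equiv), Et3N (4 equiv), CH2Cl2, −78 → 0 °C; chromatography on Et3N-deactivated silica
Reagents that add atoms: triethylsilyl trifluoromethanesulfonate, CC[Si](CC)(CC)OS(=O)(=O)C(F)(F)F
Why: Silyl triflate/amine enol silylation of the methyl ketone (its methyl group is the only enolisable position) gives the 2-silyloxydiene and protects the tertiary alcohol in the same operation, as in the preparation of 1-alkoxy-3-silyloxybutadienes.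

Step 7
Reactants: 6 methyl 2-diazo-2-(1,4-dioxaspiro[4.4]non-7-en-7-yl)acetate; 11 (1E)-1-(4-methoxybenzyloxy)-3-(triethylsilyloxy)-2-[2-(triethylsilyloxy)propan-2-yl]buta-1,3-diene
Product: 13 methyl 3,3-(ethylenedioxy)-6β-(4-methoxybenzyloxy)-8,11-bis(triethylsilyloxy)-15-nor-5αH-guaia-1(10),7-dien-14-oate, via cis-divinylcyclopropane 12 (not isolated)
Conditions: dirhodium tetrakis[(R)-N-(4-dodecylphenylsulfonyl)prolinate] (1 mol %), hexanes, −26 °C, slow addition of 6 to 11 (1.5 equiv); then 25 °C
Reagents that add atoms: none
Why: The dirhodium prolinate turns 6 into a donor/acceptor vinylcarbenoid that adds to the terminal, electron-rich and unhindered C9=C8 silyl enol ether bond of 11 to give the cis-divinylcyclopropane 12. A [3,3]-sigmatropic (Cope) shift through a boat transition state then cleaves C8–C10 and forms C5–C6, giving the cyclohepta-1,4-diene 13 (C1=C10, C7=C8); the formal [4+3] annulation of vinyldiazoacetates with dienes under chiral dirhodium prolinate catalysis is the closest known reaction type. The seven-membered ring is closed by this sigmatropic expansion of the three-membered ring, not by an end-to-end cyclisation, so no ring-size competition arises. C6 takes its absolute configuration from the catalyst: the (R)-prolinate is expected to attack the carbenoid face it uses in styrene cyclopropanation, giving the cyclopropane in which C10→C8→C9 runs clockwise seen from the vinyl-bearing face, and the concerted shift transfers this chirality to C6 (β oxygen). C5 is fixed relative to C6 by the boat geometry and the (E)-enol ether, which place the two inward-pointing hydrogens cis (5α-H, 6α-H). The step needs site selectivity (C9=C8 over the trisubstituted C6=C7 bond and over benzylic C–H insertion), secured by the 1,1-disubstituted enol ether terminus; cis-divinyl diastereoselectivity, which follows from the usual preference of the alkene's π substituent for the donor side of the carbenoid; and a concerted course, which hydrocarbon solvent and low temperature favour over ionisation of the donor–acceptor cyclopropane.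

Step 8
Reactants: 13 methyl 3,3-(ethylenedioxy)-6β-(4-methoxybenzyloxy)-8,11-bis(triethylsilyloxy)-15-nor-5αH-guaia-1(10),7-dien-14-oate
Product: 14 methyl 3,3-(ethylenedioxy)-6β-(4-methoxybenzyloxy)-8-oxo-11-(triethylsilyloxy)-15-nor-5αH,7αH-guai-1(10)-en-14-oate
Conditions: Bu4NF (1.05 equiv), AcOH (1.5 equiv), THF, −78 → −40 °C; used directly
Reagents that add atoms: none
Why: Buffered fluoride cleaves the silyl enol ether far faster than the tertiary silyl ether, and the enolate is protonated as it forms on the α face, anti to the pseudoaxial C6 ether, which should give 7α-H (C11 cis to the C6 oxygen) under kinetic control; low temperature and acetic acid guard against epimerisation and β-elimination.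

Step 9
Reactants: 14 methyl 3,3-(ethylenedioxy)-6β-(4-methoxybenzyloxy)-8-oxo-11-(triethylsilyloxy)-15-nor-5αH,7αH-guai-1(10)-en-14-oate
Product: 15 methyl 3,3-(ethylenedioxy)-8β-hydroxy-6β-(4-methoxybenzyloxy)-11-(triethylsilyloxy)-15-nor-5αH,7αH-guai-1(10)-en-14-oate
Conditions: LiBH(s-Bu)3, THF, −78 °C
Reagents that add atoms: none
Why: The bulky trialkylborohydride attacks the C8 ketone from the α face, anti to the adjacent β-oriented C11 group, giving the cis (8β) alcohol as in reductions of 2-substituted cycloalkanones; the tetrasubstituted enoate is inert to conjugate hydride addition.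

Step 10
Reactants: 15 methyl 3,3-(ethylenedioxy)-8β-hydroxy-6β-(4-methoxybenzyloxy)-11-(triethylsilyloxy)-15-nor-5αH,7αH-guai-1(10)-en-14-oate
Product: 16 methyl 8β-(tert-butyldimethylsilyloxy)-3,3-(ethylenedioxy)-6β-(4-methoxybenzyloxy)-11-(triethylsilyloxy)-15-nor-5αH,7αH-guai-1(10)-en-14-oate
Conditions: TBSOTf, 2,6-lutidine, CH2Cl2, −78 → 0 °C
Reagents that add atoms: tert-butyldimethylsilyl trifluoromethanesulfonate, CC(C)(C)[Si](C)(C)OS(=O)(=O)C(F)(F)F
Why: Silyl triflate silylation of a hindered secondary alcohol; the bulky, non-coordinating ether keeps the β-oriented C8 oxygen from directing the later epoxidation and hydrogenation.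

Step 11
Reactants: 16 methyl 8β-(tert-butyldimethylsilyloxy)-3,3-(ethylenedioxy)-6β-(4-methoxybenzyloxy)-11-(triethylsilyloxy)-15-nor-5αH,7αH-guai-1(10)-en-14-oate
Product: 17 8β-(tert-butyldimethylsilyloxy)-3,3-(ethylenedioxy)-6β-(4-methoxybenzyloxy)-11-(triethylsilyloxy)-15-nor-5αH,7αH-guai-1(10)-en-14-ol
Conditions: i-Bu2AlH (3 equiv), CH2Cl2, −78 → −20 °C; aq. potassium sodium tartrate
Reagents that add atoms: none
Why: 1,2-Reduction of the conjugated ester to the allylic alcohol by a dialkylaluminium hydride; ketal and ethers are unaffected.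

Step 12
Reactants: 17 8β-(tert-butyldimethylsilyloxy)-3,3-(ethylenedioxy)-6β-(4-methoxybenzyloxy)-11-(triethylsilyloxy)-15-nor-5αH,7αH-guai-1(10)-en-14-ol
Product: 18 8β-(tert-butyldimethylsilyloxy)-1α,10α-epoxy-3,3-(ethylenedioxy)-6β-(4-methoxybenzyloxy)-11-(triethylsilyloxy)-15-nor-5αH,7αH-guaian-14-ol
Conditions: VO(acac)2 (5 mol %), t-BuOOH, CH2Cl2, 0 → 25 °C
Reagents that add atoms: tert-butyl hydroperoxide, CC(C)(C)OO
Why: Hydroxyl-directed vanadium-catalysed epoxidation of the tetrasubstituted allylic alcohol; the CH2OH group can reach either face, but the α face carries only hydrogens at C5–C8 while the β face carries the PMB ether, C11 and the TBS ether, so oxygen should be delivered to the α face and fix C1.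

Step 13
Reactants: 18 8β-(tert-butyldimethylsilyloxy)-1α,10α-epoxy-3,3-(ethylenedioxy)-6β-(4-methoxybenzyloxy)-11-(triethylsilyloxy)-15-nor-5αH,7αH-guaian-14-ol
Product: 20 8β-(tert-butyldimethylsilyloxy)-3,3-(ethylenedioxy)-6β-(4-methoxybenzyloxy)-11-(triethylsilyloxy)-15-nor-5αH,7αH-guai-10(14)-en-1α-ol, via epoxy iodide 19 (not isolated)
Conditions: PPh3, I2, imidazole, THF, 0 °C; then Zn dust, AcOH, 0 → 25 °C
Reagents that add atoms: none
Why: Appel-type conversion of the primary alcohol into the iodide, then zinc-mediated reductive opening of the 2,3-epoxy iodide (β-elimination), gives the transposed tertiary allylic alcohol; the C1–O bond is not touched, so the α configuration is retained.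

Step 14
Reactants: 20 8β-(tert-butyldimethylsilyloxy)-3,3-(ethylenedioxy)-6β-(4-methoxybenzyloxy)-11-(triethylsilyloxy)-15-nor-5αH,7αH-guai-10(14)-en-1α-ol
Product: 21 8β-(tert-butyldimethylsilyloxy)-3,3-(ethylenedioxy)-6β-(4-methoxybenzyloxy)-11-(triethylsilyloxy)-15-nor-5αH,7αH,10αH-guaian-1α-ol
Conditions: H2 (1 atm), [Ir(cod)(PCy3)(py)]PF6 (5 mol %), CH2Cl2, 25 °C
Reagents that add atoms: none
Why: Hydroxyl-directed homogeneous hydrogenation: the cationic iridium catalyst binds the C1 hydroxyl and delivers hydrogen to the α face of the exocyclic alkene, placing 10-H α and the C10 methyl β; the PMB ether is stable to homogeneous hydrogenation.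

Step 15
Reactants: 21 8β-(tert-butyldimethylsilyloxy)-3,3-(ethylenedioxy)-6β-(4-methoxybenzyloxy)-11-(triethylsilyloxy)-15-nor-5αH,7αH,10αH-guaian-1α-ol
Product: 22 8β-(tert-butyldimethylsilyloxy)-1α-hydroxy-6β-(4-methoxybenzyloxy)-11-(triethylsilyloxy)-15-nor-5αH,7αH,10αH-guaian-3-one
Conditions: PPTS (cat.), acetone/H2O, 40 °C
Reagents that add atoms: water, O
Why: Mild acid-catalysed hydrolysis (transketalisation) of the dioxolane; the weak acid is chosen so that the tertiary β-hydroxy ketone does not dehydrate and the TBS and tertiary TES ethers persist.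

Step 16
Reactants: 22 8β-(tert-butyldimethylsilyloxy)-1α-hydroxy-6β-(4-methoxybenzyloxy)-11-(triethylsilyloxy)-15-nor-5αH,7αH,10αH-guaian-3-one
Product: 23 8β-(tert-butyldimethylsilyloxy)-1α-hydroxy-6β-(4-methoxybenzyloxy)-11-(triethylsilyloxy)-5αH,7αH,10αH-guaian-3-one (mixture of C4 epimers)
Conditions: LiN(i-Pr)2 (2.3 equiv), THF, −78 °C; MeI, −78 → −40 °C
Reagents that add atoms: iodomethane, CI
Why: α′-Alkylation of a β-hydroxy ketone dianion: the C1 alkoxide and the quaternary C1 turn kinetic enolisation away from C2 to C4, and the enolate is methylated there; the C4 configuration is irrelevant because C4 becomes sp2 in the next step.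

Step 17
Reactants: 23 8β-(tert-butyldimethylsilyloxy)-1α-hydroxy-6β-(4-methoxybenzyloxy)-11-(triethylsilyloxy)-5αH,7αH,10αH-guaian-3-one (mixture of C4 epimers)
Product: 24 8β-(tert-butyldimethylsilyloxy)-1α-hydroxy-6β-(4-methoxybenzyloxy)-11-(triethylsilyloxy)-7αH,10αH-guai-4-en-3-one
Conditions: 2-iodoxybenzoic acid (IBX, 2.5 equiv), 4-methoxypyridine N-oxide (2.5 equiv), DMSO, 25 °C
Reagents that add atoms: none
Why: IBX dehydrogenation of a ketone through its enol: only the C3–C4 enol has a β hydrogen (C5–H), because C1 is quaternary, so unsaturation can only enter at C4=C5; both C4 epimers converge and the C5 stereocentre is erased.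

Step 18
Reactants: 24 8β-(tert-butyldimethylsilyloxy)-1α-hydroxy-6β-(4-methoxybenzyloxy)-11-(triethylsilyloxy)-7αH,10αH-guai-4-en-3-one
Product: 25 1α,8β,11-trihydroxy-6β-(4-methoxybenzyloxy)-7αH,10αH-guai-4-en-3-one
Conditions: HF·pyridine, pyridine, THF, 0 → 25 °C
Reagents that add atoms: none
Why: Fluoride-mediated cleavage of both silyl ethers under weakly acidic, non-basic conditions that spare the γ-hydroxy enone (no retro-aldol) and the PMB ether.

Step 19
Reactants: 25 1α,8β,11-trihydroxy-6β-(4-methoxybenzyloxy)-7αH,10αH-guai-4-en-3-one; 26 angelic acid ((Z)-2-methylbut-2-enoic acid)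
Product: 28 8β-angeloyloxy-1α,11-dihydroxy-6β-(4-methoxybenzyloxy)-7αH,10αH-guai-4-en-3-one, via mixed anhydride 27 (not isolated)
Conditions: 26, 2,4,6-trichlorobenzoyl chloride, Et3N, toluene, 25 °C; then 25, toluene, 80 °C (no 4-dimethylaminopyridine)
Reagents that add atoms: none
Why: Yamaguchi-type mixed-anhydride esterification without a nucleophilic catalyst is the established way to make angelates without Z to E isomerisation; only the secondary C8 hydroxyl is acylated, the two tertiary hydroxyls being inert under these conditions.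

Step 20
Reactants: 28 8β-angeloyloxy-1α,11-dihydroxy-6β-(4-methoxybenzyloxy)-7αH,10αH-guai-4-en-3-one
Product: 29 11-acetoxy-8β-angeloyloxy-1α-hydroxy-6β-(4-methoxybenzyloxy)-7αH,10αH-guai-4-en-3-one
Conditions: Ac2O, 4-dimethylaminopyridine, Et3N, CH2Cl2, 25 °C
Reagents that add atoms: acetic anhydride, CC(=O)OC(C)=O
Why: Nucleophile-catalysed acetylation of a tertiary alcohol; the dimethylcarbinol at C11 is far more accessible than the ring-fusion C1 hydroxyl, which is flanked by three ring carbons and deactivated by the enone, so monoacetylation at C11 is expected.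

Step 21
Reactants: 29 11-acetoxy-8β-angeloyloxy-1α-hydroxy-6β-(4-methoxybenzyloxy)-7αH,10αH-guai-4-en-3-one
Product: 30 11-acetoxy-8β-angeloyloxy-1α,6β-dihydroxy-7αH,10αH-guai-4-en-3-one (target CNP0273287.1; 1R,6R,7S,8R,10S)
Conditions: DDQ, CH2Cl2/pH 7 buffer, 0 → 25 °C
Reagents that add atoms: none
Why: Oxidative cleavage of the PMB ether by DDQ under neutral conditions leaves both esters, the enone and the tertiary alcohol untouched; the electron-poor allylic alcohol that is released is not oxidised further.

## Compound list

1 | 1,4-dioxaspiro[4.4]nonan-7-one | O=C1CCC2(C1)OCCO2 | starting material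
2 | 1,4-dioxaspiro[4.4]non-7-en-7-yl trifluoromethanesulfonate | FC(F)(F)S(=O)(=O)OC1=CCC2(C1)OCCO2 | intermediate
3 | methyl bromoacetate | COC(=O)CBr | starting material
4 | (2-methoxy-2-oxoethyl)zinc bromide (bromozinc ester enolate) | COC(=O)C[Zn]Br | intermediate (not isolated)
5 | methyl 2-(1,4-dioxaspiro[4.4]non-7-en-7-yl)acetate | COC(=O)CC1=CCC2(C1)OCCO2 | intermediate
6 | methyl 2-diazo-2-(1,4-dioxaspiro[4.4]non-7-en-7-yl)acetate | COC(=O)C(=[N+]=[N-])C1=CCC2(C1)OCCO2 | intermediate
7 | 3-(ethoxymethylidene)pentane-2,4-dione | CCOC=C(C(C)=O)C(C)=O | starting material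
8 | 4-methoxybenzyl alcohol | COc1ccc(CO)cc1 | starting material
9 | 3-[(4-methoxybenzyloxy)methylidene]pentane-2,4-dione | COc1ccc(COC=C(C(C)=O)C(C)=O)cc1 | intermediate
10 | (E)-4-hydroxy-3-[(4-methoxybenzyloxy)methylidene]-4-methylpentan-2-one | CC(=O)/C(=C/OCc1ccc(OC)cc1)C(C)(C)O | intermediate
11 | (1E)-1-(4-methoxybenzyloxy)-3-(triethylsilyloxy)-2-[2-(triethylsilyloxy)propan-2-yl]buta-1,3-diene | C=C(O[Si](CC)(CC)CC)/C(=C/OCc1ccc(OC)cc1)C(C)(C)O[Si](CC)(CC)CC | intermediate
12 | methyl 1-(1,4-dioxaspiro[4.4]non-7-en-7-yl)-2-[(E)-1-(4-methoxybenzyloxy)-3-methyl-3-(triethylsilyloxy)but-1-en-2-yl]-2-(triethylsilyloxy)cyclopropane-1-carboxylate, the two alkenyl groups cis | COC(=O)[C@@]1(C2=CCC3(C2)OCCO3)C[C@]1(O[Si](CC)(CC)CC)/C(=C/OCc4ccc(OC)cc4)C(C)(C)O[Si](CC)(CC)CC | intermediate (not isolated)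
13 | methyl 3,3-(ethylenedioxy)-6β-(4-methoxybenzyloxy)-8,11-bis(triethylsilyloxy)-15-nor-5αH-guaia-1(10),7-dien-14-oate | COC(=O)C1=C2CC3(OCCO3)C[C@@H]2[C@H](OCc4ccc(OC)cc4)C(C(C)(C)O[Si](CC)(CC)CC)=C(O[Si](CC)(CC)CC)C1 | intermediate
14 | methyl 3,3-(ethylenedioxy)-6β-(4-methoxybenzyloxy)-8-oxo-11-(triethylsilyloxy)-15-nor-5αH,7αH-guai-1(10)-en-14-oate | COC(=O)C1=C2CC3(OCCO3)C[C@@H]2[C@H](OCc4ccc(OC)cc4)[C@H](C(C)(C)O[Si](CC)(CC)CC)C(=O)C1 | intermediate
15 | methyl 3,3-(ethylenedioxy)-8β-hydroxy-6β-(4-methoxybenzyloxy)-11-(triethylsilyloxy)-15-nor-5αH,7αH-guai-1(10)-en-14-oate | COC(=O)C1=C2CC3(OCCO3)C[C@@H]2[C@H](OCc4ccc(OC)cc4)[C@H](C(C)(C)O[Si](CC)(CC)CC)[C@H](O)C1 | intermediate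
16 | methyl 8β-(tert-butyldimethylsilyloxy)-3,3-(ethylenedioxy)-6β-(4-methoxybenzyloxy)-11-(triethylsilyloxy)-15-nor-5αH,7αH-guai-1(10)-en-14-oate | COC(=O)C1=C2CC3(OCCO3)C[C@@H]2[C@H](OCc4ccc(OC)cc4)[C@H](C(C)(C)O[Si](CC)(CC)CC)[C@H](O[Si](C)(C)C(C)(C)C)C1 | intermediate
17 | 8β-(tert-butyldimethylsilyloxy)-3,3-(ethylenedioxy)-6β-(4-methoxybenzyloxy)-11-(triethylsilyloxy)-15-nor-5αH,7αH-guai-1(10)-en-14-ol | OCC1=C2CC3(OCCO3)C[C@@H]2[C@H](OCc4ccc(OC)cc4)[C@H](C(C)(C)O[Si](CC)(CC)CC)[C@H](O[Si](C)(C)C(C)(C)C)C1 | intermediate
18 | 8β-(tert-butyldimethylsilyloxy)-1α,10α-epoxy-3,3-(ethylenedioxy)-6β-(4-methoxybenzyloxy)-11-(triethylsilyloxy)-15-nor-5αH,7αH-guaian-14-ol | OC[C@@]12O[C@]23CC4(OCCO4)C[C@@H]3[C@H](OCc5ccc(OC)cc5)[C@H](C(C)(C)O[Si](CC)(CC)CC)[C@H](O[Si](C)(C)C(C)(C)C)C1 | intermediate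
19 | 8β-(tert-butyldimethylsilyloxy)-1α,10α-epoxy-3,3-(ethylenedioxy)-14-iodo-6β-(4-methoxybenzyloxy)-11-(triethylsilyloxy)-15-nor-5αH,7αH-guaiane | IC[C@@]12O[C@]23CC4(OCCO4)C[C@@H]3[C@H](OCc5ccc(OC)cc5)[C@H](C(C)(C)O[Si](CC)(CC)CC)[C@H](O[Si](C)(C)C(C)(C)C)C1 | intermediate (not isolated)
20 | 8β-(tert-butyldimethylsilyloxy)-3,3-(ethylenedioxy)-6β-(4-methoxybenzyloxy)-11-(triethylsilyloxy)-15-nor-5αH,7αH-guai-10(14)-en-1α-ol | CC(C)(C)[Si](C)(C)O[C@@H]1CC(=C)[C@]2(O)CC3(OCCO3)C[C@@H]2[C@H](OCc4ccc(OC)cc4)[C@@H]1C(C)(C)O[Si](CC)(CC)CC | intermediate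
21 | 8β-(tert-butyldimethylsilyloxy)-3,3-(ethylenedioxy)-6β-(4-methoxybenzyloxy)-11-(triethylsilyloxy)-15-nor-5αH,7αH,10αH-guaian-1α-ol | CC(C)(C)[Si](C)(C)O[C@@H]1C[C@H](C)[C@]2(O)CC3(OCCO3)C[C@@H]2[C@H](OCc4ccc(OC)cc4)[C@@H]1C(C)(C)O[Si](CC)(CC)CC | intermediate
22 | 8β-(tert-butyldimethylsilyloxy)-1α-hydroxy-6β-(4-methoxybenzyloxy)-11-(triethylsilyloxy)-15-nor-5αH,7αH,10αH-guaian-3-one | CC(C)(C)[Si](C)(C)O[C@@H]1C[C@H](C)[C@]2(O)CC(=O)C[C@@H]2[C@H](OCc3ccc(OC)cc3)[C@@H]1C(C)(C)O[Si](CC)(CC)CC | intermediate
23 | 8β-(tert-butyldimethylsilyloxy)-1α-hydroxy-6β-(4-methoxybenzyloxy)-11-(triethylsilyloxy)-5αH,7αH,10αH-guaian-3-one, both C4 epimers | CC(C)(C)[Si](C)(C)O[C@@H]1C[C@H](C)[C@]2(O)CC(=O)C(C)[C@@H]2[C@H](OCc3ccc(OC)cc3)[C@@H]1C(C)(C)O[Si](CC)(CC)CC | intermediate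
24 | 8β-(tert-butyldimethylsilyloxy)-1α-hydroxy-6β-(4-methoxybenzyloxy)-11-(triethylsilyloxy)-7αH,10αH-guai-4-en-3-one | CC(C)(C)[Si](C)(C)O[C@@H]1C[C@H](C)[C@]2(O)CC(=O)C(C)=C2[C@H](OCc3ccc(OC)cc3)[C@@H]1C(C)(C)O[Si](CC)(CC)CC | intermediate
25 | 1α,8β,11-trihydroxy-6β-(4-methoxybenzyloxy)-7αH,10αH-guai-4-en-3-one | O[C@@H]1C[C@H](C)[C@]2(O)CC(=O)C(C)=C2[C@H](OCc3ccc(OC)cc3)[C@@H]1C(C)(C)O | intermediate
26 | angelic acid, (Z)-2-methylbut-2-enoic acid | C/C=C(/C)C(=O)O | starting material
27 | (Z)-2-methylbut-2-enoic 2,4,6-trichlorobenzoic anhydride | C/C=C(/C)C(=O)OC(=O)c1c(Cl)cc(Cl)cc1Cl | intermediate (not isolated)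
28 | 8β-angeloyloxy-1α,11-dihydroxy-6β-(4-methoxybenzyloxy)-7αH,10αH-guai-4-en-3-one | C/C=C(/C)C(=O)O[C@@H]1C[C@H](C)[C@]2(O)CC(=O)C(C)=C2[C@H](OCc3ccc(OC)cc3)[C@@H]1C(C)(C)O | intermediate
29 | 11-acetoxy-8β-angeloyloxy-1α-hydroxy-6β-(4-methoxybenzyloxy)-7αH,10αH-guai-4-en-3-one | C/C=C(/C)C(=O)O[C@@H]1C[C@H](C)[C@]2(O)CC(=O)C(C)=C2[C@H](OCc3ccc(OC)cc3)[C@@H]1C(C)(C)OC(C)=O | intermediate
30 | 11-acetoxy-8β-angeloyloxy-1α,6β-dihydroxy-7αH,10αH-guai-4-en-3-one (CNP0273287.1) | C/C=C(/C)C(=O)O[C@@H]1C[C@H](C)[C@]2(O)CC(=O)C(C)=C2[C@H](O)[C@@H]1C(C)(C)OC(C)=O | target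

## Step count and least certain steps

Total: 21 steps. Longest linear sequence: 18 steps (steps 1–3 or 4–6, then 7–21).

**Step 7 (key step).** The most likely failure is loss of enantiomeric purity or diversion of the cascade. Cyclopropane 12 is a vicinal donor–acceptor cyclopropane, and heterolysis of C8–C10 before the sigmatropic shift would pass through an achiral zwitterion (racemisation or formal [3+2] closure). The hindered 2,3-disubstituted diene may also fit the catalyst pocket poorly, so that carbene dimerisation or benzylic C–H insertion at the PMB group competes. Should the sense of induction be opposite to that expected, the enantiomeric (S)-prolinate catalyst would be used. As a fallback that replaces catalyst control by classical resolution, alcohol 15 of insufficient enantiomeric purity would be esterified with (S)-O-methylmandelic acid (dicyclohexylcarbodiimide, catalytic 4-dimethylaminopyridine, CH2Cl2, 0 °C). The major diastereomer, the C8 (S)-O-methylmandelate ester F1, would be separated by chromatography or crystallisation and cleaved with K2CO3 in methanol, returning to enantiopure 15.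

**Step 5.** Conjugate addition–elimination at the methine carbon (displacement of the PMB oxide) or a second addition may compete with the desired single 1,2-addition, because the alkoxymethylidene diketone is a strong Michael acceptor. The fallback masks the acceptor as an isoxazole. It sets out from 7, which with hydroxylamine hydrochloride in ethanol gives 1-(5-methylisoxazol-4-yl)ethanone F2, an ordinary methyl ketone. MeMgBr at −78 °C gives 2-(5-methylisoxazol-4-yl)propan-2-ol F3. Reductive N–O cleavage with Mo(CO)6 in wet acetonitrile gives (Z)-3-(aminomethylidene)-4-hydroxy-4-methylpentan-2-one F4, and aqueous oxalic acid hydrolyses it to 4-hydroxy-3-(hydroxymethylidene)-4-methylpentan-2-one F5. Mitsunobu O-alkylation of this acidic enol with 8 returns to 10.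

**Step 8.** Once the C8 ketone is unmasked, epimerisation at C7 towards the less crowded trans arrangement, or β-elimination of the C6 or C11 oxygen, can occur under the fluoride conditions, and protonation may not be fully face-selective. The fallback changes the order so that the enolate is released without fluoride and the ketone is reduced in the flask in which it forms. It sets out from 13: i-Bu2AlH reduces the ester first to the allylic alcohol enol ether F6. MeLi (2.2 equiv, THF, 0 °C) then liberates the lithium enolate, a hindered phenol protonates it at −78 °C to the transient hydroxy ketone F7, and LiBH(s-Bu)3 added to the same flask gives the 8β,14-diol F8. Double silylation (TBSOTf, 2,6-lutidine) gives the bis-TBS ether F9, and brief treatment with HF·pyridine removes the primary allylic silyl group, returning to 17.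

**Step 16.** Proton exchange between product and enolate can cause over-methylation, the lithium aldolate can open by retro-aldol cleavage on warming, and some enolisation towards C2 cannot be excluded. The fallback introduces the methyl group by cross-coupling instead of enolate alkylation. It sets out from 22: the same IBX dehydrogenation gives the unmethylated enone F10 (C4=C5 is again the only possible position). Iodine with pyridine, or with 4-dimethylaminopyridine as the nucleophilic catalyst, gives the α-iodoenone F11, and Stille coupling with tetramethylstannane (Pd2(dba)3, AsPh3, CuI, N-methylpyrrolidinone, 60 °C) returns to 24.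

**Step 20.** Acylation of the hindered tertiary C11 hydroxyl may be slow, and forcing it risks acetylation of the C1 hydroxyl or nucleophile-induced Z to E isomerisation of the angelate. The fallback installs the acetate before the angelate. It sets out from 24: controlled HF·pyridine at 0 °C removes the triethylsilyl group first, giving the C11 alcohol F12 with the C8 TBS ether intact. Acetylation (Ac2O, 4-dimethylaminopyridine, if necessary warm, with no angelate present) gives the C11 acetate F13. Longer exposure to HF·pyridine gives the C8 alcohol F14, and esterification with the mixed anhydride 27 as in step 19 returns to 29.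

## Further compounds

F1 | step 7 | C8 (S)-O-methylmandelate ester of 15 | COC(=O)C1=C2CC3(OCCO3)C[C@@H]2[C@H](OCc4ccc(OC)cc4)[C@H](C(C)(C)O[Si](CC)(CC)CC)[C@H](OC(=O)[C@@H](OC)c5ccccc5)C1
F2 | step 5 | 1-(5-methylisoxazol-4-yl)ethanone | CC(=O)c1cnoc1C
F3 | step 5 | 2-(5-methylisoxazol-4-yl)propan-2-ol | Cc1oncc1C(C)(C)O
F4 | step 5 | (Z)-3-(aminomethylidene)-4-hydroxy-4-methylpentan-2-one | CC(=O)/C(=C\N)C(C)(C)O
F5 | step 5 | 4-hydroxy-3-(hydroxymethylidene)-4-methylpentan-2-one | CC(=O)C(=CO)C(C)(C)O
F6 | step 8 | 3,3-(ethylenedioxy)-6β-(4-methoxybenzyloxy)-8,11-bis(triethylsilyloxy)-15-nor-5αH-guaia-1(10),7-dien-14-ol | OCC1=C2CC3(OCCO3)C[C@@H]2[C@H](OCc4ccc(OC)cc4)C(C(C)(C)O[Si](CC)(CC)CC)=C(O[Si](CC)(CC)CC)C1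
F7 | step 8 | 3,3-(ethylenedioxy)-14-hydroxy-6β-(4-methoxybenzyloxy)-11-(triethylsilyloxy)-15-nor-5αH,7αH-guai-1(10)-en-8-one | OCC1=C2CC3(OCCO3)C[C@@H]2[C@H](OCc4ccc(OC)cc4)[C@H](C(C)(C)O[Si](CC)(CC)CC)C(=O)C1
F8 | step 8 | 3,3-(ethylenedioxy)-6β-(4-methoxybenzyloxy)-11-(triethylsilyloxy)-15-nor-5αH,7αH-guai-1(10)-ene-8β,14-diol | OCC1=C2CC3(OCCO3)C[C@@H]2[C@H](OCc4ccc(OC)cc4)[C@H](C(C)(C)O[Si](CC)(CC)CC)[C@H](O)C1
F9 | step 8 | 8β,14-bis(tert-butyldimethylsilyloxy)-3,3-(ethylenedioxy)-6β-(4-methoxybenzyloxy)-11-(triethylsilyloxy)-15-nor-5αH,7αH-guai-1(10)-ene | CC(C)(C)[Si](C)(C)OCC1=C2CC3(OCCO3)C[C@@H]2[C@H](OCc4ccc(OC)cc4)[C@H](C(C)(C)O[Si](CC)(CC)CC)[C@H](O[Si](C)(C)C(C)(C)C)C1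
F10 | step 16 | 8β-(tert-butyldimethylsilyloxy)-1α-hydroxy-6β-(4-methoxybenzyloxy)-11-(triethylsilyloxy)-15-nor-7αH,10αH-guai-4-en-3-one | CC(C)(C)[Si](C)(C)O[C@@H]1C[C@H](C)[C@]2(O)CC(=O)C=C2[C@H](OCc3ccc(OC)cc3)[C@@H]1C(C)(C)O[Si](CC)(CC)CC
F11 | step 16 | 8β-(tert-butyldimethylsilyloxy)-1α-hydroxy-4-iodo-6β-(4-methoxybenzyloxy)-11-(triethylsilyloxy)-15-nor-7αH,10αH-guai-4-en-3-one | CC(C)(C)[Si](C)(C)O[C@@H]1C[C@H](C)[C@]2(O)CC(=O)C(I)=C2[C@H](OCc3ccc(OC)cc3)[C@@H]1C(C)(C)O[Si](CC)(CC)CC
F12 | step 20 | 8β-(tert-butyldimethylsilyloxy)-1α,11-dihydroxy-6β-(4-methoxybenzyloxy)-7αH,10αH-guai-4-en-3-one | CC(C)(C)[Si](C)(C)O[C@@H]1C[C@H](C)[C@]2(O)CC(=O)C(C)=C2[C@H](OCc3ccc(OC)cc3)[C@@H]1C(C)(C)O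
F13 | step 20 | 11-acetoxy-8β-(tert-butyldimethylsilyloxy)-1α-hydroxy-6β-(4-methoxybenzyloxy)-7αH,10αH-guai-4-en-3-one | CC(C)(C)[Si](C)(C)O[C@@H]1C[C@H](C)[C@]2(O)CC(=O)C(C)=C2[C@H](OCc3ccc(OC)cc3)[C@@H]1C(C)(C)OC(C)=O
F14 | step 20 | 11-acetoxy-1α,8β-dihydroxy-6β-(4-methoxybenzyloxy)-7αH,10αH-guai-4-en-3-one | O[C@@H]1C[C@H](C)[C@]2(O)CC(=O)C(C)=C2[C@H](OCc3ccc(OC)cc3)[C@@H]1C(C)(C)OC(C)=O
A1 | alternative 1 | 11-acetoxy-3,6,8-tris(tert-butyldimethylsilyloxy)guai-3-en-1-ol (product of the transannular ene closure) | CC(C)(C)[Si](C)(C)O[C@@H]1C[C@H](C)[C@]2(O)CC(O[Si](C)(C)C(C)(C)C)=C(C)[C@@H]2[C@H](O[Si](C)(C)C(C)(C)C)[C@@H]1C(C)(C)OC(C)=O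
A2 | alternative 2 | 8-(tert-butyldimethylsilyloxy)-3,3-(ethylenedioxy)-1-(methoxymethoxy)guaia-4,11-dien-6-ol (product of the ring contraction) | CC(C)(C)[Si](C)(C)O[C@@H]1C[C@H](C)[C@]2(OCOC)CC3(OCCO3)C(C)=C2[C@H](O)[C@@H]1C(C)=C
A3 | alternative 3 | 6-benzyloxy-7-(2-hydroxypropan-2-yl)-10-methyl-5-(3-oxobutan-2-yl)cycloheptane-1,8-dione, guaiane numbering (product of the two-carbon ring expansion) | O=C1C[C@H](C)C(=O)[C@H]([C@@H](C)C(C)=O)[C@H](OCc2ccccc2)[C@@H]1C(C)(C)O
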